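The north run stalls near 0.299 M of Pdt with 0.901 M of Ptn still in the flask, and the east run, charged with 1.80 M of Ptn, ends lower at 0.274 M, so you need a stall that more Ptn does not lift.

| setting | north | east | south | south-west |
|---|---|---|---|---|
| Sbt | 0.800 M | 0.800 M | 1.60 M | 0.260 M |
| Ptn | 1.20 M | 1.80 M | 1.20 M | 1.20 M |
| Ctl | 0.00160 M | 0.00160 M | 0.00160 M | 5.30 × 10⁻⁴ M |
| time |  |  |  | 260 h |

- north run (time / h: [Pdt] / M): 10: 0.078; 16: 0.099; 26: 0.129; 41: 0.173; 65: 0.209; 100: 0.234; 160: 0.280; 260: 0.299
- east run (time / h: [Pdt] / M): 10: 0.056; 16: 0.097; 26: 0.126; 41: 0.175; 65: 0.208; 100: 0.255; 160: 0.263; 260: 0.274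
- south run (time / h: [Pdt] / M): 10: 0.095; 16: 0.157; 26: 0.212; 41: 0.256; 65: 0.300; 100: 0.341; 160: 0.387; 260: 0.397

(standard deviation of a reading: 0.01 M)

- Overall: Sbt + Ptn -> Pdt, with Ctl as catalyst.
- Constant volume, constant temperature.
- The analysis sees a species whether free or bound.
- An order is taken over about fifteen percent of the charge, up and down.

1. order of the initial rate in [Sbt], near the charge of the north run, the rate being that where two percent of its Sbt are Pdt (one fixed amount of Pdt, the same in the runs compared)
2. order of the initial rate in [Ptn], near the charge of the north run, the rate being that where two percent of its Sbt are Pdt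
3. Pdt in the south-west run at 260 h, as a share of the Sbt charged

Why does it stall? In the north run Sbt is the limiting reagent, its 0.800 M standing below the 1.20 M of Ptn, while in the south run the 1.60 M of Sbt stands above that same charge of Ptn, so Ptn is the limiting reagent there; yet the south run reads only 0.0980 M more Pdt at 260 h than the north run, and the share of the Sbt charged falls from 37.4 % to 24.8 %. I read this as a product path k[Sbt], first order in Sbt and order 0 in Ptn (east and north read 0.097 M and 0.099 M at 16 h), competing with a loss of Sbt that is second order.

Let S× be the [Sbt] at which the two paths take Sbt equally fast, Q the Sbt charge and P∞ the final Pdt. Far under S× the rule gives P∞ = Q; far over it, S× ln(Q/S×), so doubling Q adds S× ln(2), which gives 0.141 M. The joined form is P∞ = S× ln(1 + Q/S×), and putting the first value back into it once gives the crossover concentration 0.159 M. That predicts 0.286 M for north and 0.382 M for south.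

How fast? Integrating the same two paths, the north reading of 0.209 M at 65 h gives k = 0.0120 h⁻¹.

What does the south-west run do? It carries 0.331 of the Ctl of north, but the three runs share one Ctl charge, so they show no order in Ctl. If k follows Ctl to the first power, S× becomes 0.0528 M, the ceiling is 36.1 % of the Sbt charged, and 260 h gives 29.0 %. If k ignored Ctl, 260 h would give 57.6 %. I commit to the first-power end, 29.0 %, with orders of one in Sbt and 0 in Ptn.

The forecast, reading the stall as “strong product inhibition”, gives 0.9, 0 and 33 %, above my share.

The flask gives orders of 1.0 and 0.0031 and 42.4 % for the south-west run.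

    Ctl + Sbt → Ctl.Sbt (69.48 L mol⁻¹ h⁻¹)
    Ctl.Sbt + Ptn → J (770.4 L mol⁻¹ h⁻¹)
    J → Pdt + Ctl (439.2 h⁻¹)
    2 Sbt → L (0.03118 L mol⁻¹ h⁻¹)
    2 Ctl ⇌ Ctl2, settled at all times (29300 L mol⁻¹)

That share stands above my first-power ceiling of 36.1 %, and the scheme pairs Ctl into a dimer with the constant 29300 L mol⁻¹. Sharing the charge between Ctl and its dimer, with Ctl.Sbt and J neglected, leaves 8.70 × 10⁻⁵ M of free Ctl in the south-west run. S× is then that amount times 69.5 L mol⁻¹ h⁻¹, over 2 × 0.0312 L mol⁻¹ h⁻¹, which comes to 0.0969 M. The joined form puts the ceiling of the south-west run at 48.6 %, and at 260 h the flask stands below it, at 42.4 %.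

All runs are calculated from invented constants, noise included.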